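## Analysis of the target

The target **27** is a 2-methoxy-3,5-dimethyl-4H-pyran-4-one bonded through C6 to C7 of a cis-fused bicyclo[4.2.0]oct-3-ene (C1 and C6 at the ring fusion, C7 and C8 in the four-membered ring). A peroxide bridges C2 and C5, so the six-membered ring is also a 2,3-dioxabicyclo[2.2.2]octene. There are six stereocentres: C1 and C7 are quaternary, and C1, C8, C7 and C6 are contiguous on the cyclobutane. The C1 methyl, the C6 hydrogen, the C7 methyl and the C8 methyl all lie on the convex face of the cyclobutane. The pyranone lies on its concave face, and the peroxide lies on the face of the six-membered ring turned away from the cyclobutane. Once the O–O bond is present, hydrides, low-valent metals and bases are excluded (C2–H is next to oxygen). Its precursor, a bicyclo[4.2.0]octa-2,4-diene, can ring-open electrocyclically on heating, and the cyclobutane is at risk whenever a cation or a carbanion is generated next to it while an acceptor sits on C7. The hard part is the fully substituted cyclobutane with three cis methyl groups on consecutive carbons and its only functional carbon on the hindered face. The strategy rests on C7: it carries exactly one carboxyl-level carbon, so the ring C1–C8–C7–C6 is the contracted form of a cyclopentanone fused at C1 and C6, and the C7–C8 bond can be made by a Wolff shift that pushes the carbonyl carbon out of the ring.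

Hydrindane intermediates are numbered as indenes: C3a becomes C1, C7a becomes C6, C1 becomes C7, C3 becomes C8, and C2 is expelled.

## Retrosynthetic reasoning

**27 to 26.** The two C–O bonds at C2 and C5 are cut together, which returns diene **26** and a [4+2] photooxygenation as the last step. No other step tolerates the peroxide, and the cyclobutane with its concave-face pyranone shields one face of the diene, so the cycloaddition itself sets C2 and C5.

**26 to 21 and 22.** The pyranone is opened at its lactone C–O bond and at the C5–C6 bond of the heterocycle. This gives aldehyde **21** and β-keto ester **22**; forward, a dianion aldol (**23**), oxidation (**24**), lactonisation (**25**) and O-methylation at the lactone carbonyl rebuild it. An aldehyde is used rather than ester **19** because C7 is quaternary and the carbonyl sits on the concave face.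

**21 to 19 to 18.** The C7–CH3 bond is cut. Ester **18** has a hydrogen on C7 and serves as the enolate precursor. A small methyl electrophile should take the convex face of the planar enolate, leaving the carboxyl carbon on the concave face where the target needs it; reduction and re-oxidation then give **21**.

**18 to 16 (key).** The C7–C8 bond is cut and a carbonyl carbon is re-inserted between C7 and C8, giving α-diazoketone **16**. Forward, loss of dinitrogen with a 1,2-shift of C3 gives ketene **17**, which the alcohol solvent traps. The ring closes by migration, so the cis fusion and the configuration of the migrating carbon are carried over unchanged.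

**16 to 14.** The diazo group is removed from C1. Ketone **14** has a single methylene next to the carbonyl, so activation as the trifluoroacetyl derivative **15** and sulfonyl azide transfer can only occur there.

**14 to 12 to 11 to 10.** The six-membered ring is brought to the diene level before the contraction. After it, a ketone at C4 of the bicyclooctane could only be converted through its C5 enolate, which can expel the ester-stabilised C7 carbanion and open the cyclobutane, or through an allyl cation next to the cyclobutane, which invites ring expansion. Before the contraction neither hazard exists. In **10** the β-keto ester protects C2 as its enolate while the C6 ketone is converted to dienyl triflate **11**. The same β-keto ester, as its dianion, then directs the C3 methyl group (**12**). One palladium-catalysed hydride transfer finally removes the triflate and the allyl ester, the latter by way of acid **13**.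

**10 to 9.** The C1–C7a bond is cut. Dienone **9** has two enantiotopic enone arms on a prochiral quaternary carbon, and a chiral bifunctional catalyst chooses one of them in an intramolecular Michael addition, setting C3a and C7a. An acidic 1,3-dicarbonyl donor is used because this closure places the donor carbonyl inside the new five-membered ring, which is geometrically reluctant for a simple ketone enolate or enamine. The tether carries no stereocentre, so the catalyst is the only source of asymmetry.

**9 to 5 and 8; 8 to 6; 5 to 4 to 1 and 2.** The β-keto ester is cut between its ketone carbon and the methylene, giving aldehyde **5** and diazoacetate **8** (Roskamp homologation). **8** comes from acetoacetate **6** through **7**. **5** comes from cleavage of the allyl group of **4**, and **4** from phenol **1** and allyl bromide **2** by C-allylation at an ortho carbon (**3**) and a Cope shift to the para position.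

## Alternatives that were turned down

**Alternative 1:** The C2–O bond of the peroxide is disconnected, so the bridge would be closed by intramolecular conjugate addition of a tertiary C5 hydroperoxide, 6-(5-hydroperoxy-1,3,5,7,8-pentamethyl-4-oxobicyclo[4.2.0]oct-2-en-7-yl)-2-methoxy-3,5-dimethyl-4H-pyran-4-one **A2**, onto C2 of its own enone, giving the epidioxy ketone **A1**.
- For it: the C5 oxygen would be placed by ground-state enolate oxygenation, and no facial selectivity of a cycloaddition is needed.
- Against it: the addition must create an enolate (C3=C4–O) inside a bicyclo[2.2.2] frame whose π system is nearly orthogonal to the forming C2–O bond, so it is stereoelectronically poor and easily reversed. **A2** is an α-hydroperoxy ketone prone to C–C cleavage. **A1** still needs its C4 ketone and saturated C3 converted to the C3=C4 alkene, and every way of doing that (hydride, strong base, zerovalent palladium) attacks the O–O bond.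
- Comparison: the chosen route forms both C–O bonds in the final step on **26** with nothing left to do afterwards. Alternative 1 is not stronger on any point; its one advantage (no reliance on diene face selectivity) is not needed here, because the cyclobutane already differentiates the faces.

**Alternative 2:** C1–C2 and C5–C6 are disconnected. Methyl (1R,4R)-1,3,4-trimethylcyclobut-2-ene-1-carboxylate **A4** would add as dienophile to 2,4-dimethylthiophene 1,1-dioxide **A5**, and cheletropic loss of the sulfone bridge would give the diene ester **A3**, which is identical with **19**.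
- For it: it is convergent and reaches **19** in one step from **A4**. If **A4** were available in a few steps it would be shorter than the eleven steps to **19** here, so it is stronger on step count at that stage.
- Against it: **A4** is an unactivated trisubstituted cyclobutene and needs strong heating, at which the product diene can scramble by electrocyclic ring opening. Which end of the unsymmetrical diene bonds to C1 depends only on small alkyl biases. **A5** dimerises. Enantiopure **A4**, with its quaternary centre and cis methyl groups, is itself much of the original problem.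
- Comparison: the chosen route fixes the methyl positions of the six-membered ring by their origin in **1** and sets each cyclobutane centre in a separate ground-state step.

**Alternative 3:** C1–C8 and C6–C7 are disconnected. Photoexcited mesitylene **A8** would add across one of its ring bonds to 8-phenylmenthyl tiglate **A7** (enantiomer matched to the required cyclobutane configuration) in an ortho [2+2] cycloaddition, giving the auxiliary ester **A6**.
- For it: it is by far the shortest. One step builds the carbocycle with all five methyl groups, all ring bonds of **A8** are equivalent, and the tiglate geometry supplies the cis C7/C8 methyl groups. On step economy it is clearly stronger than the chosen route.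
- Against it: ortho versus meta addition, head-to-head versus head-to-tail orientation and exo/endo selectivity are all open. The tiglate isomerises under irradiation. An ester auxiliary exerts little facial control in an excited-state reaction. The product diene absorbs light and can ring-open or add again.
- Comparison: the chosen route is much longer but sets relative and absolute configuration by defined ground-state events.

Key step: step 10

Assumption: the quinine-derived thiourea of step 5 is taken to attack the enone arm that leads to (3aR,7aS)-**10**. This sense of induction is by analogy; the quinidine-derived pseudoenantiomer would be used if the other arm reacts.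

## Route

**Step 1**
Reactants: 1 2,4,6-trimethylphenol; 2 allyl bromide
Product: 4 4-allyl-2,4,6-trimethylcyclohexa-2,5-dien-1-one, via ortho-dienone 3 (not isolated)
Conditions: NaH, PhMe, 0 → 23 °C; then 90 °C
Reagents that add atoms: none
Why: In a non-polar medium the sodium phenoxide is alkylated on the methyl-bearing ortho carbon to give 3, and on warming 3 undergoes a Cope [3,3] shift of the allyl group to C4, giving the cross-conjugated dienone 4. The O-allyl ether formed alongside is separated; it is the aromatic sink of this manifold, which is why 4 is not approached from the ether.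

**Step 2**
Reactants: 4 4-allyl-2,4,6-trimethylcyclohexa-2,5-dien-1-one
Product: 5 2-(1,3,5-trimethyl-4-oxocyclohexa-2,5-dien-1-yl)acetaldehyde
Conditions: OsO4 (2 mol %), NaIO4, 2,6-lutidine, dioxane–H2O, 23 °C
Reagents that add atoms: osmium tetroxide, O=[Os](=O)(=O)=O (transfers the oxygen atom; kept in turnover by sodium periodate, [Na+].[O-]I(=O)(=O)=O)
Why: Lemieux–Johnson cleavage; OsO4 should dihydroxylate the electron-rich monosubstituted alkene in preference to the hindered, electron-poor enone double bonds, and periodate cleaves the diol.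

**Step 3**
Reactants: 6 allyl acetoacetate
Product: 8 allyl diazoacetate, via allyl 2-diazo-3-oxobutanoate 7 (not isolated)
Conditions: 4-AcNHC6H4SO2N3, Et3N, MeCN, 0 → 23 °C; then LiOH, H2O, 23 °C
Reagents that add atoms: 4-acetamidobenzenesulfonyl azide, CC(=O)Nc1ccc(cc1)S(=O)(=O)N=[N+]=[N-]
Why: Regitz diazo transfer to the active methylene followed by hydroxide-induced deacetylation, the usual preparation of diazoacetates; 8 is handled as a solution.

**Step 4**
Reactants: 5 2-(1,3,5-trimethyl-4-oxocyclohexa-2,5-dien-1-yl)acetaldehyde; 8 allyl diazoacetate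
Product: 9 allyl 3-oxo-4-(1,3,5-trimethyl-4-oxocyclohexa-2,5-dien-1-yl)butanoate
Conditions: SnCl2 (10 mol %), CH2Cl2, 23 °C
Reagents that add atoms: none
Why: Roskamp homologation; the divalent tin Lewis acid activates the aldehyde, the diazo carbon adds, and a 1,2-hydride shift with loss of dinitrogen gives the β-keto ester. The dienone is inert, and 9 is taken on promptly to limit uncatalysed cyclisation.

**Step 5**
Reactants: 9 allyl 3-oxo-4-(1,3,5-trimethyl-4-oxocyclohexa-2,5-dien-1-yl)butanoate
Product: 10 allyl (3aR,7aS)-3a,5,7-trimethyl-2,6-dioxo-2,3,3a,6,7,7a-hexahydro-1H-indene-1-carboxylate (cis-fused; C1 and C7 as epimer mixtures)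
Conditions: 1-[3,5-bis(trifluoromethyl)phenyl]-3-[(8α,9S)-6′-methoxycinchonan-9-yl]thiourea (10 mol %), PhMe, 0 °C
Reagents that add atoms: none
Why: Bifunctional amine–thiourea catalysed intramolecular Michael addition (5-exo-trig) of the β-keto ester to one of the two enantiotopic enone arms. The tether can reach the β-carbon only from its own face, so the fusion is cis, and the catalyst's choice of arm sets C3a and C7a. C1 and C7 are epimerisable and are erased in steps 6 to 8.

**Step 6**
Reactants: 10 allyl (3aR,7aS)-3a,5,7-trimethyl-2,6-dioxo-2,3,3a,6,7,7a-hexahydro-1H-indene-1-carboxylate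
Product: 11 allyl 3a,5,7-trimethyl-2-oxo-6-[(trifluoromethylsulfonyl)oxy]-2,3,3a,7a-tetrahydro-1H-indene-1-carboxylate (ring fusion as in 10)
Conditions: KN(SiMe3)2 (2.1 equiv), THF, −78 °C; N-(5-chloropyridin-2-yl)NTf2, −78 °C
Reagents that add atoms: N-(5-chloropyridin-2-yl)bis(trifluoromethanesulfonimide), O=S(=O)(N(c1ccc(Cl)cn1)S(=O)(=O)C(F)(F)F)C(F)(F)F
Why: The first equivalent of base forms the β-keto ester enolate, which protects C2. The second removes C7–H, the only proton α to the C6 ketone, and the more basic cross-conjugated dienolate should be O-triflated selectively. The silazide is too weak to deprotonate C3.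

**Step 7**
Reactants: 11 allyl 3a,5,7-trimethyl-2-oxo-6-[(trifluoromethylsulfonyl)oxy]-2,3,3a,7a-tetrahydro-1H-indene-1-carboxylate
Product: 12 allyl 3,3a,5,7-tetramethyl-2-oxo-6-[(trifluoromethylsulfonyl)oxy]-2,3,3a,7a-tetrahydro-1H-indene-1-carboxylate (3-methyl cis to the 3a-methyl)
Conditions: LiN(iPr)2 (2.2 equiv), THF, −78 → −30 °C; MeI, −78 → −30 °C
Reagents that add atoms: iodomethane, CI
Why: γ-Alkylation of a β-keto ester dianion; the second charge sits on C3, the more reactive carbon. Allylic 1,2-strain with the C7 methyl keeps C1 pseudoaxial at C7a, which turns the C3a–C4 bond nearly perpendicular to the dianion plane on the concave side, so iodomethane should enter anti to it, cis to the angular methyl. The temperature is kept low to avoid a dianionic Carroll rearrangement of the allyl ester.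

**Step 8**
Reactants: 12 allyl 3,3a,5,7-tetramethyl-2-oxo-6-[(trifluoromethylsulfonyl)oxy]-2,3,3a,7a-tetrahydro-1H-indene-1-carboxylate
Product: 14 (3R,3aS,7aR)-3,3a,5,7-tetramethyl-1,3,3a,7a-tetrahydro-2H-inden-2-one, via β-keto acid 13 (not isolated)
Conditions: Pd(OAc)2 (5 mol %), PPh3, HCO2H, Et3N, DMF, 40 °C
Reagents that add atoms: none
Why: Zerovalent palladium inserts into both the allyl ester and the dienyl triflate. Formate reduces the π-allyl complex to propene and the alkenylpalladium to C–H, and acid 13 decarboxylates. The buffered, near-neutral medium should leave the C3 centre as set in step 7.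

**Step 9**
Reactants: 14 (3R,3aS,7aR)-3,3a,5,7-tetramethyl-1,3,3a,7a-tetrahydro-2H-inden-2-one
Product: 16 (3R,3aS,7aR)-1-diazo-3,3a,5,7-tetramethyl-1,3,3a,7a-tetrahydro-2H-inden-2-one, via 1-trifluoroacetyl ketone 15 (not isolated)
Conditions: LiN(SiMe3)2, THF, −78 °C; CF3CO2CH2CF3; then MsN3, Et3N, H2O, MeCN, 23 °C
Reagents that add atoms: methanesulfonyl azide, CS(=O)(=O)N=[N+]=[N-] (both nitrogen atoms of 16); 2,2,2-trifluoroethyl trifluoroacetate, O=C(OCC(F)(F)F)C(F)(F)F (the trifluoroacetyl group of 15)
Why: Detrifluoroacetylative diazo transfer; kinetic deprotonation takes the only methylene next to the ketone (C1), C-acylation gives 15, and azide transfer with loss of the trifluoroacetyl group gives the diazoketone. C3 is not enolised under these conditions.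

**Step 10**
Reactants: 16 (3R,3aS,7aR)-1-diazo-3,3a,5,7-tetramethyl-1,3,3a,7a-tetrahydro-2H-inden-2-one
Product: 18 methyl (1S,6R,7S,8S)-1,3,5,8-tetramethylbicyclo[4.2.0]octa-2,4-diene-7-carboxylate, via ketene 17 (not isolated)
Conditions: hν (405 nm), MeOH, 0 °C
Reagents that add atoms: methanol, CO
Why: Excitation of the diazoketone, which the ring holds s-cis with the C2–C3 bond anti-periplanar to the departing dinitrogen, expels N2 while C3 shifts from the carbonyl carbon to the diazo carbon, giving ketene 17; methanol adds and the ester enol is protonated. The closest known reaction type is the photochemical Wolff ring contraction of cyclic 2-diazoketones, established for five-to-four contraction (2-diazocyclopentanones to cyclobutanecarboxylates, 16-diazo-17-keto steroids to D-nor acids). The cyclobutane is closed by a 1,2-alkyl shift, not by a cyclisation, so no ring-closure trajectory has to be met and the cis fusion at C1/C6 comes unchanged from 16. C8 keeps its configuration because the migrating carbon stays on the face it is bonded to (suprafacial shift with retention). The new centre C7 is set by protonation of the enol from the convex face (ester on the concave face, as named); it is re-made in step 11, so its epimer is equally usable. The step needs migration to outrun the carbene channels (O–H insertion, 1,2-shift of the allylic C7a hydrogen), which the fixed s-cis geometry and direct, unsensitised excitation favour. It also needs light that only the diazoketone absorbs, which 405 nm provides because the isolated diene of 16 and 18 absorbs only below about 300 nm. The reaction is run cold and 18 is isolated without heating, since bicyclo[4.2.0]octa-2,4-dienes can ring-open thermally.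

**Step 11**
Reactants: 18 methyl (1S,6R,7S,8S)-1,3,5,8-tetramethylbicyclo[4.2.0]octa-2,4-diene-7-carboxylate
Product: 19 methyl (1R,6R,7S,8R)-1,3,5,7,8-pentamethylbicyclo[4.2.0]octa-2,4-diene-7-carboxylate
Conditions: LiN(iPr)2, THF, −78 °C; MeI, −78 → −20 °C
Reagents that add atoms: iodomethane, CI
Why: Alkylation of the ester enolate, which is exocyclic to the cyclobutane; iodomethane should approach the convex face, away from the six-membered ring whose C5 and C5 methyl flank the concave face. The methyl thus ends cis to the C8 methyl, the ester stays on the concave face, and C7 becomes a fixed quaternary centre.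

**Step 12**
Reactants: 19 methyl (1R,6R,7S,8R)-1,3,5,7,8-pentamethylbicyclo[4.2.0]octa-2,4-diene-7-carboxylate
Product: 20 [(1R,6R,7S,8R)-1,3,5,7,8-pentamethylbicyclo[4.2.0]octa-2,4-dien-7-yl]methanol
Conditions: LiAlH4, Et2O, 0 °C
Reagents that add atoms: none
Why: Hydride reduction of the hindered ester to the neopentyl alcohol; the diene is inert.

**Step 13**
Reactants: 20 [(1R,6R,7S,8R)-1,3,5,7,8-pentamethylbicyclo[4.2.0]octa-2,4-dien-7-yl]methanol
Product: 21 (1R,6R,7S,8R)-1,3,5,7,8-pentamethylbicyclo[4.2.0]octa-2,4-diene-7-carbaldehyde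
Conditions: Dess–Martin periodinane, NaHCO3, CH2Cl2, 0 → 23 °C
Reagents that add atoms: none
Why: Buffered Dess–Martin oxidation to the non-enolisable aldehyde under neutral conditions.

**Step 14**
Reactants: 21 (1R,6R,7S,8R)-1,3,5,7,8-pentamethylbicyclo[4.2.0]octa-2,4-diene-7-carbaldehyde; 22 methyl 2-methyl-3-oxopentanoate
Product: 23 methyl 5-hydroxy-2,4-dimethyl-3-oxo-5-[(1R,6R,7S,8R)-1,3,5,7,8-pentamethylbicyclo[4.2.0]octa-2,4-dien-7-yl]pentanoate (mixture at the three chain centres)
Conditions: 22, NaH, THF, 0 °C; n-BuLi, 0 °C; then 21, −78 °C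
Reagents that add atoms: none
Why: Aldol addition of the β-keto ester dianion through its terminal (γ) carbon to the aldehyde; the new chain centres are not controlled because all are removed in steps 15 and 16.

**Step 15**
Reactants: 23 methyl 5-hydroxy-2,4-dimethyl-3-oxo-5-[(1R,6R,7S,8R)-1,3,5,7,8-pentamethylbicyclo[4.2.0]octa-2,4-dien-7-yl]pentanoate
Product: 24 methyl 2,4-dimethyl-3,5-dioxo-5-[(1R,6R,7S,8R)-1,3,5,7,8-pentamethylbicyclo[4.2.0]octa-2,4-dien-7-yl]pentanoate
Conditions: Dess–Martin periodinane, CH2Cl2, 23 °C
Reagents that add atoms: none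
Why: Oxidation of the secondary alcohol to the enolised β,δ-diketo ester.

**Step 16**
Reactants: 24 methyl 2,4-dimethyl-3,5-dioxo-5-[(1R,6R,7S,8R)-1,3,5,7,8-pentamethylbicyclo[4.2.0]octa-2,4-dien-7-yl]pentanoate
Product: 25 4-hydroxy-3,5-dimethyl-6-[(1R,6R,7S,8R)-1,3,5,7,8-pentamethylbicyclo[4.2.0]octa-2,4-dien-7-yl]-2H-pyran-2-one
Conditions: DBU, PhMe, 23 → 40 °C
Reagents that add atoms: none
Why: Base-promoted lactonisation of the δ-keto enol onto the ester with loss of methanol gives the 4-hydroxy-2-pyranone; the temperature is capped at 40 °C to avoid electrocyclic opening of the bicyclooctadiene.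

**Step 17**
Reactants: 25 4-hydroxy-3,5-dimethyl-6-[(1R,6R,7S,8R)-1,3,5,7,8-pentamethylbicyclo[4.2.0]octa-2,4-dien-7-yl]-2H-pyran-2-one
Product: 26 2-methoxy-3,5-dimethyl-6-[(1R,6R,7S,8R)-1,3,5,7,8-pentamethylbicyclo[4.2.0]octa-2,4-dien-7-yl]-4H-pyran-4-one
Conditions: MeOTf, 2,6-di-tert-butyl-4-methylpyridine, CH2Cl2, 0 → 23 °C
Reagents that add atoms: methyl trifluoromethanesulfonate, COS(=O)(=O)C(F)(F)F
Why: A hard methylating agent alkylates the neutral hydroxypyranone at the lactone carbonyl oxygen, and loss of the 4-OH proton gives the 2-methoxy-4-pyranone; the hindered pyridine takes up the acid so the diene is not exposed to it.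

**Step 18**
Reactants: 26 2-methoxy-3,5-dimethyl-6-[(1R,6R,7S,8R)-1,3,5,7,8-pentamethylbicyclo[4.2.0]octa-2,4-dien-7-yl]-4H-pyran-4-one
Product: 27 2-methoxy-3,5-dimethyl-6-[(1R,2R,5S,6R,7S,8R)-2,5-epidioxy-1,3,5,7,8-pentamethylbicyclo[4.2.0]oct-3-en-7-yl]-4H-pyran-4-one
Conditions: O2, 5,10,15,20-tetraphenylporphyrin (cat.), hν (visible), CH2Cl2, 0 °C
Reagents that add atoms: dioxygen, O=O
Why: [4+2] cycloaddition of singlet oxygen to the cisoid cyclic diene; the cyclobutane with its concave-face pyranone covers one face, so oxygen should add to the face carrying the C1 methyl and C6–H, which gives the C2 and C5 configurations of 27.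

## Compound list

1 | 2,4,6-trimethylphenol | Cc1cc(C)c(O)c(C)c1 | starting material
2 | allyl bromide (3-bromoprop-1-ene) | C=CCBr | starting material
3 | rac-6-allyl-2,4,6-trimethylcyclohexa-2,4-dien-1-one (ortho-dienone) | C=CCC1(C)C=C(C)C=C(C)C1=O | intermediate (not isolated)
4 | 4-allyl-2,4,6-trimethylcyclohexa-2,5-dien-1-one (achiral) | C=CCC1(C)C=C(C)C(=O)C(C)=C1 | intermediate
5 | 2-(1,3,5-trimethyl-4-oxocyclohexa-2,5-dien-1-yl)acetaldehyde | O=CCC1(C)C=C(C)C(=O)C(C)=C1 | intermediate
6 | allyl acetoacetate (prop-2-en-1-yl 3-oxobutanoate) | CC(=O)CC(=O)OCC=C | starting material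
7 | allyl 2-diazo-3-oxobutanoate | CC(=O)C(=[N+]=[N-])C(=O)OCC=C | intermediate (not isolated)
8 | allyl diazoacetate | C=CCOC(=O)C=[N+]=[N-] | intermediate
9 | allyl 3-oxo-4-(1,3,5-trimethyl-4-oxocyclohexa-2,5-dien-1-yl)butanoate | C=CCOC(=O)CC(=O)CC1(C)C=C(C)C(=O)C(C)=C1 | intermediate
10 | allyl (3aR,7aS)-3a,5,7-trimethyl-2,6-dioxo-2,3,3a,6,7,7a-hexahydro-1H-indene-1-carboxylate (cis-fused; C1, C7 epimers) | C=CCOC(=O)C1C(=O)C[C@@]2(C)C=C(C)C(=O)C(C)[C@@H]12 | intermediate
11 | allyl 3a,5,7-trimethyl-2-oxo-6-[(trifluoromethylsulfonyl)oxy]-2,3,3a,7a-tetrahydro-1H-indene-1-carboxylate (ring fusion as in 10; C1 epimers) | C=CCOC(=O)C1C(=O)C[C@@]2(C)C=C(C)C(OS(=O)(=O)C(F)(F)F)=C(C)[C@@H]12 | intermediate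
12 | allyl 3,3a,5,7-tetramethyl-2-oxo-6-[(trifluoromethylsulfonyl)oxy]-2,3,3a,7a-tetrahydro-1H-indene-1-carboxylate (3-methyl cis to 3a-methyl; C1 epimers) | C=CCOC(=O)C1C(=O)[C@H](C)[C@@]2(C)C=C(C)C(OS(=O)(=O)C(F)(F)F)=C(C)[C@@H]12 | intermediate
13 | 3,3a,5,7-tetramethyl-2-oxo-2,3,3a,7a-tetrahydro-1H-indene-1-carboxylic acid (ring centres as in 14) | OC(=O)C1C(=O)[C@H](C)[C@@]2(C)C=C(C)C=C(C)[C@@H]12 | intermediate (not isolated)
14 | (3R,3aS,7aR)-3,3a,5,7-tetramethyl-1,3,3a,7a-tetrahydro-2H-inden-2-one | C1C(=O)[C@H](C)[C@@]2(C)C=C(C)C=C(C)[C@@H]12 | intermediate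
15 | 3,3a,5,7-tetramethyl-1-(trifluoroacetyl)-1,3,3a,7a-tetrahydro-2H-inden-2-one (ring centres as in 14) | O=C(C1C(=O)[C@H](C)[C@@]2(C)C=C(C)C=C(C)[C@@H]12)C(F)(F)F | intermediate (not isolated)
16 | (3R,3aS,7aR)-1-diazo-3,3a,5,7-tetramethyl-1,3,3a,7a-tetrahydro-2H-inden-2-one | [N-]=[N+]=C1C(=O)[C@H](C)[C@@]2(C)C=C(C)C=C(C)[C@@H]12 | intermediate (key-step precursor)
17 | (1,3,5,8-tetramethylbicyclo[4.2.0]octa-2,4-dien-7-ylidene)methanone, the ketene (C1, C6, C8 as in 18) | O=C=C1[C@H](C)[C@@]2(C)C=C(C)C=C(C)[C@@H]12 | intermediate (not isolated)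
18 | methyl (1S,6R,7S,8S)-1,3,5,8-tetramethylbicyclo[4.2.0]octa-2,4-diene-7-carboxylate | COC(=O)[C@H]1[C@H](C)[C@@]2(C)C=C(C)C=C(C)[C@@H]12 | intermediate (key-step product)
19 | methyl (1R,6R,7S,8R)-1,3,5,7,8-pentamethylbicyclo[4.2.0]octa-2,4-diene-7-carboxylate | COC(=O)[C@@]1(C)[C@H](C)[C@@]2(C)C=C(C)C=C(C)[C@@H]12 | intermediate
20 | [(1R,6R,7S,8R)-1,3,5,7,8-pentamethylbicyclo[4.2.0]octa-2,4-dien-7-yl]methanol | OC[C@@]1(C)[C@H](C)[C@@]2(C)C=C(C)C=C(C)[C@@H]12 | intermediate
21 | (1R,6R,7S,8R)-1,3,5,7,8-pentamethylbicyclo[4.2.0]octa-2,4-diene-7-carbaldehyde | O=C[C@@]1(C)[C@H](C)[C@@]2(C)C=C(C)C=C(C)[C@@H]12 | intermediate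
22 | methyl 2-methyl-3-oxopentanoate (racemic) | CCC(=O)C(C)C(=O)OC | starting material
23 | methyl 5-hydroxy-2,4-dimethyl-3-oxo-5-[(1R,6R,7S,8R)-1,3,5,7,8-pentamethylbicyclo[4.2.0]octa-2,4-dien-7-yl]pentanoate (chain centres mixed) | COC(=O)C(C)C(=O)C(C)C(O)[C@@]1(C)[C@H](C)[C@@]2(C)C=C(C)C=C(C)[C@@H]12 | intermediate
24 | methyl 2,4-dimethyl-3,5-dioxo-5-[(1R,6R,7S,8R)-1,3,5,7,8-pentamethylbicyclo[4.2.0]octa-2,4-dien-7-yl]pentanoate | COC(=O)C(C)C(=O)C(C)C(=O)[C@@]1(C)[C@H](C)[C@@]2(C)C=C(C)C=C(C)[C@@H]12 | intermediate
25 | 4-hydroxy-3,5-dimethyl-6-[(1R,6R,7S,8R)-1,3,5,7,8-pentamethylbicyclo[4.2.0]octa-2,4-dien-7-yl]-2H-pyran-2-one | O=c1oc([C@@]2(C)[C@H](C)[C@@]3(C)C=C(C)C=C(C)[C@@H]23)c(C)c(O)c1C | intermediate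
26 | 2-methoxy-3,5-dimethyl-6-[(1R,6R,7S,8R)-1,3,5,7,8-pentamethylbicyclo[4.2.0]octa-2,4-dien-7-yl]-4H-pyran-4-one | COc1oc([C@@]2(C)[C@H](C)[C@@]3(C)C=C(C)C=C(C)[C@@H]23)c(C)c(=O)c1C | intermediate
27 | 2-methoxy-3,5-dimethyl-6-[(1R,2R,5S,6R,7S,8R)-2,5-epidioxy-1,3,5,7,8-pentamethylbicyclo[4.2.0]oct-3-en-7-yl]-4H-pyran-4-one | COc1oc([C@@]2(C)[C@H](C)[C@@]3(C)[C@@H]4OO[C@@](C)(C=C4C)[C@@H]23)c(C)c(=O)c1C | target

## Step count and least certain steps

Total: 18 steps. Longest linear sequence: 17 steps (1 to 27; step 3 is a one-step side branch).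

**Step 10 (key step).** The most likely failure is diversion of the excited diazoketone into carbene chemistry, namely insertion into the O–H bond of the solvent or a 1,2-shift of the allylic hydrogen on C7a. This is because the competing ring contraction has to build a strained, fully substituted four-membered ring. Fallback, from 16 back to 21: irradiation at 405 nm in THF containing N,O-dimethylhydroxylamine, so that no hydroxylic solvent is present and ketene 17 is taken up by the amine as (1S,6R,7S,8S)-N-methoxy-N,1,3,5,8-pentamethylbicyclo[4.2.0]octa-2,4-diene-7-carboxamide F1. Deprotonation with LiN(iPr)2 and methylation with MeI would give (1R,6R,7S,8R)-N-methoxy-N,1,3,5,7,8-hexamethylbicyclo[4.2.0]octa-2,4-diene-7-carboxamide F2, and LiAlH4 at −78 °C would reduce F2 directly to aldehyde 21, replacing steps 11 to 13 by two operations.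

**Step 5.** The most likely failure is insufficient discrimination between the two enone arms, or closure so slow (both arms carry an α-methyl group) that uncatalysed, racemic cyclisation competes. Fallback, from 9 back to 10, uses a covalent chiral controller instead of a catalyst. Condensation of 9 with the enantiomer of 1-phenylethylamine that leads to (3aR,7aS)-10 would give allyl (Z)-3-[(1-phenylethyl)amino]-4-(1,3,5-trimethyl-4-oxocyclohexa-2,5-dien-1-yl)but-2-enoate F3. Warming in toluene (60 °C) should let the chiral secondary enamine add to one arm in an aza-ene-type Michael addition, giving allyl 3a,5,7-trimethyl-6-oxo-2-[(1-phenylethyl)amino]-3a,6,7,7a-tetrahydro-3H-indene-1-carboxylate F4. Aqueous acetic acid would then hydrolyse F4 to 10 and release the amine.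

**Step 7.** The most likely failure is methylation on the concave face, or erosion of the C3 centre in steps 8 and 9. The convex face is flanked by the angular methyl, so the facial preference rests on a conformational argument and not on a large steric difference. Fallback, from 11 back to 12, delivers hydrogen to C3 instead of methyl. The dianion of 11 is quenched with CH2=NMe2+ I− to give allyl 3-[(dimethylamino)methyl]-3a,5,7-trimethyl-2-oxo-6-[(trifluoromethylsulfonyl)oxy]-2,3,3a,7a-tetrahydro-1H-indene-1-carboxylate F5. Quaternisation with MeI and elimination with DBU give allyl 3a,5,7-trimethyl-3-methylidene-2-oxo-6-[(trifluoromethylsulfonyl)oxy]-2,3,3a,7a-tetrahydro-1H-indene-1-carboxylate F6. Conjugate reduction with [(Ph3P)CuH]6 and protonation then give 12. A proton should follow the same facial preference that misplaced the methyl, which puts the methyl on the required face.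

**Step 11.** The most likely failure is poor or reversed facial selectivity of the enolate methylation, because the convex face is flanked by the cis methyl on C8. Fallback for the reversed sense, from 18 back to 20, exchanges the roles of the two C7 substituents. The enolate of 18 is quenched with gaseous formaldehyde to give methyl 7-(hydroxymethyl)-1,3,5,8-tetramethylbicyclo[4.2.0]octa-2,4-diene-7-carboxylate F7, with the hydroxymethyl on the face the electrophile prefers. Silylation (t-BuMe2SiCl, imidazole) gives methyl 7-({[tert-butyl(dimethyl)silyl]oxy}methyl)-1,3,5,8-tetramethylbicyclo[4.2.0]octa-2,4-diene-7-carboxylate F8. LiAlH4 gives [7-({[tert-butyl(dimethyl)silyl]oxy}methyl)-1,3,5,8-tetramethylbicyclo[4.2.0]octa-2,4-dien-7-yl]methanol F9, and MsCl/Et3N its methanesulfonate F10. LiEt3BH reduces F10 to tert-butyl(dimethyl){[1,3,5,7,8-pentamethylbicyclo[4.2.0]octa-2,4-dien-7-yl]methoxy}silane F11, in which the former ester carbon is now the C7 methyl. Bu4NF then gives alcohol 20. If the selectivity is merely low, the C7 epimers of 19 are separated.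

**Step 1.** The most likely failure is O-allylation of the phenoxide together with leakage of 3 back to the aromatic allyl ether (retro-Claisen) during the Cope step, which lowers throughput to 4. Fallback, from 1 directly to 4, is oxidative dearomatisation instead of enolate-type alkylation: PhI(OAc)2 and allyltrimethylsilane in (CF3)2CHOH at 0 °C, where the oxidised phenol is attacked at the para carbon by the silane (oxidative Hosomi–Sakurai allylation). No new compound is formed.

## Further compounds

F1 | step 10 | (1S,6R,7S,8S)-N-methoxy-N,1,3,5,8-pentamethylbicyclo[4.2.0]octa-2,4-diene-7-carboxamide | CON(C)C(=O)[C@H]1[C@H](C)[C@@]2(C)C=C(C)C=C(C)[C@@H]12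
F2 | step 10 | (1R,6R,7S,8R)-N-methoxy-N,1,3,5,7,8-hexamethylbicyclo[4.2.0]octa-2,4-diene-7-carboxamide | CON(C)C(=O)[C@@]1(C)[C@H](C)[C@@]2(C)C=C(C)C=C(C)[C@@H]12
F3 | step 5 | allyl (Z)-3-[(1-phenylethyl)amino]-4-(1,3,5-trimethyl-4-oxocyclohexa-2,5-dien-1-yl)but-2-enoate (the SMILES of F3 and F4 omit the configuration of the amine) | C=CCOC(=O)/C=C(\NC(C)c1ccccc1)CC1(C)C=C(C)C(=O)C(C)=C1
F4 | step 5 | allyl 3a,5,7-trimethyl-6-oxo-2-[(1-phenylethyl)amino]-3a,6,7,7a-tetrahydro-3H-indene-1-carboxylate (ring fusion as in 10) | C=CCOC(=O)C1=C(NC(C)c2ccccc2)C[C@@]3(C)C=C(C)C(=O)C(C)[C@@H]13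
F5 | step 7 | allyl 3-[(dimethylamino)methyl]-3a,5,7-trimethyl-2-oxo-6-[(trifluoromethylsulfonyl)oxy]-2,3,3a,7a-tetrahydro-1H-indene-1-carboxylate | C=CCOC(=O)C1C(=O)C(CN(C)C)[C@@]2(C)C=C(C)C(OS(=O)(=O)C(F)(F)F)=C(C)[C@@H]12
F6 | step 7 | allyl 3a,5,7-trimethyl-3-methylidene-2-oxo-6-[(trifluoromethylsulfonyl)oxy]-2,3,3a,7a-tetrahydro-1H-indene-1-carboxylate | C=CCOC(=O)C1C(=O)C(=C)[C@@]2(C)C=C(C)C(OS(=O)(=O)C(F)(F)F)=C(C)[C@@H]12
F7 | step 11 | methyl 7-(hydroxymethyl)-1,3,5,8-tetramethylbicyclo[4.2.0]octa-2,4-diene-7-carboxylate (hydroxymethyl on the concave face) | OC[C@@]1(C(=O)OC)[C@H](C)[C@@]2(C)C=C(C)C=C(C)[C@@H]12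
F8 | step 11 | methyl 7-({[tert-butyl(dimethyl)silyl]oxy}methyl)-1,3,5,8-tetramethylbicyclo[4.2.0]octa-2,4-diene-7-carboxylate | CC(C)(C)[Si](C)(C)OC[C@@]1(C(=O)OC)[C@H](C)[C@@]2(C)C=C(C)C=C(C)[C@@H]12
F9 | step 11 | [7-({[tert-butyl(dimethyl)silyl]oxy}methyl)-1,3,5,8-tetramethylbicyclo[4.2.0]octa-2,4-dien-7-yl]methanol | CC(C)(C)[Si](C)(C)OC[C@@]1(CO)[C@H](C)[C@@]2(C)C=C(C)C=C(C)[C@@H]12
F10 | step 11 | [7-({[tert-butyl(dimethyl)silyl]oxy}methyl)-1,3,5,8-tetramethylbicyclo[4.2.0]octa-2,4-dien-7-yl]methyl methanesulfonate | CC(C)(C)[Si](C)(C)OC[C@@]1(COS(C)(=O)=O)[C@H](C)[C@@]2(C)C=C(C)C=C(C)[C@@H]12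
F11 | step 11 | tert-butyl(dimethyl){[1,3,5,7,8-pentamethylbicyclo[4.2.0]octa-2,4-dien-7-yl]methoxy}silane | CC(C)(C)[Si](C)(C)OC[C@@]1(C)[C@H](C)[C@@]2(C)C=C(C)C=C(C)[C@@H]12
F0 | step 1 | none | none
A1 | alternative 1 | 6-(2,5-epidioxy-1,3,5,7,8-pentamethyl-4-oxobicyclo[4.2.0]oct-7-yl)-2-methoxy-3,5-dimethyl-4H-pyran-4-one | COc1oc([C@@]2(C)[C@H](C)[C@@]3(C)[C@@H]4OO[C@@](C)(C(=O)[C@H]4C)[C@@H]23)c(C)c(=O)c1C
A2 | alternative 1 | 6-(5-hydroperoxy-1,3,5,7,8-pentamethyl-4-oxobicyclo[4.2.0]oct-2-en-7-yl)-2-methoxy-3,5-dimethyl-4H-pyran-4-one | COc1oc([C@@]2(C)[C@H](C)[C@@]3(C)C=C(C)C(=O)[C@](C)(OO)[C@@H]23)c(C)c(=O)c1C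
A3 | alternative 2 | methyl (1R,6R,7S,8R)-1,3,5,7,8-pentamethylbicyclo[4.2.0]octa-2,4-diene-7-carboxylate (identical with 19) | COC(=O)[C@@]1(C)[C@H](C)[C@@]2(C)C=C(C)C=C(C)[C@@H]12
A4 | alternative 2 | methyl (1R,4R)-1,3,4-trimethylcyclobut-2-ene-1-carboxylate | COC(=O)[C@@]1(C)[C@H](C)C(C)=C1
A5 | alternative 2 | 2,4-dimethylthiophene 1,1-dioxide | O=S1(=O)C=C(C)C=C1C
A6 | alternative 3 | 8-phenylmenthyl 1,3,5,7,8-pentamethylbicyclo[4.2.0]octa-2,4-diene-7-carboxylate (the SMILES of A6 and A7 omit the stereocentres of the auxiliary) | CC1CCC(C(C1)OC(=O)[C@@]2(C)[C@H](C)[C@@]3(C)C=C(C)C=C(C)[C@@H]23)C(C)(C)c1ccccc1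
A7 | alternative 3 | 8-phenylmenthyl tiglate [(E)-2-methylbut-2-enoate] | CC1CCC(C(C1)OC(=O)/C(C)=C/C)C(C)(C)c1ccccc1
A8 | alternative 3 | mesitylene (1,3,5-trimethylbenzene) | Cc1cc(C)cc(C)c1
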